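(The numbers in the tables are simulated from invented constants.)

Try to make Q past half of G's charge, reckoned on E: it cannot be done, since each Q takes two G. That caps Sunday's at 25.0%, Thursday's at 40.0% and Tuesday's at 100%. G is the limiting reagent in the first two, charged below E.

| setting | amber | teal | Sunday's | Thursday's | Tuesday's |
|---|---|---|---|---|---|
| E | 0.29 M | 0.29 M | 0.29 M | 0.29 M | 0.29 M |
| G | 0.087 M | 0.42 M | 0.145 M | 0.232 M | 0.580 M |
| remark | run made earlier | run made earlier |  |  |  |
| time |  |  | 8.0 h | 8.0 h | 8.0 h |

- amber (time / h: Q / %, E / %): 0.333: 0, 91.4; 0.667: 0, 85.1; 1.00: 0.4, 80.8; 2.00: 0.6, 75.6; 4.00: 0.4, 72.4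
- teal (time / h: Q / %, E / %): 0.333: 0.7, 63.4; 1.00: 2.3, 33.5; 2.00: 5.9, 20.1; 3.00: 8.7, 15.6; 4.00: 10.8, 13.6

(each reading ± 0.3 percentage points)

1. how much Q is there at the end, in percent of the E charged: for each flask in turn (Sunday's, Thursday's, Tuesday's)

- a reading or a percentage of Q counts all its forms, free or not
- a reading of E is of its free form alone

Now tighten the caps. Work in fractions of the E charged: e for E, d for the once-exchanged form D, q for Q and g for free G. Then d = 1 − e − q, less any E held bound to Q, which the readings do not show, and g is the charge ratio less d less 2q. E falls fast and then stalls while Q creeps, so take Q's rate as first order in free G and in D. Read teal at 3.00 h with that bound E set aside: d is at most 75.7% and g at least 51.7%. Bound E lowers d and raises g by the same amount, and the two partly cancel in their product. Q climbs from 5.9% to 10.8% around that hour, which gives the Q-making constant, Q gained per hour per unit of d times g, as 0.0626 h⁻¹.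

Since d + g cannot pass the charge ratio, their product cannot pass the square of half that ratio. Multiply by the constant and the time: the ceilings become 3.13% for Sunday's, 8.01% for Thursday's and 50.1% for Tuesday's. Tighten Tuesday's further: with E gone, d and g both equal 1 − q, so q is the constant times the time, divided by 1 plus that product. Any E remaining, free or bound to Q, lowers d times g, so this gives a ceiling of 33.4%. Start that clock at 2.00 h instead, when teal's E had fallen to 20.1%, and the floor is 27.3%.

The forecast, in whose words “Q forms slowly”, gives 1.5%, 4.5% and 32%, the last inside my bracket.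

The flasks give 1.54%, 5.06% and 33.0%, Tuesday's just under my ceiling.

    E + G ⇌ J + D (K = 9.50, k = 0.0620 L mol⁻¹ min⁻¹)
    D + G ⇌ J + Q (K = 38.0, k = 0.00380 L mol⁻¹ min⁻¹)
    E + Q ⇌ L, settled at all times (K = 13.0 L mol⁻¹)

Take Thursday's. At 4.00 h, D stands at 59.2% and G at 18.4% of its own charge, so the constant promises 2.2 percentage points by 8.00 h, and the flask gains 2 points. Thursday's stays low through the falling level of G and the early hour of reading acting together. Without the fall of G, Q stands at 26.7%; read ten times later, it stands at 21.6%.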